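**Retrosynthetic overview**

1. The two 24-nor-friedelane halves are joined only through a cis-fused 1,4-dioxane (aromatic C2, C3, O2, O3 of the upper half; C3', C4' of the lower half). Both C–O bonds (O3–C4', O2–C3') are cut in one retro-[4+2], giving the o-quinone of 6-oxopristimerol (heterodiene) and tingenone (dienophile).
2. Enabling feature: C3' (hemiketal carbon with OH, next to the C2' ketone) and C4' (O- and methyl-bearing, next to the C5'=C6'–C7'=C8' diene) are the two carbons of the enol C3'(OH)=C4'(CH3) of a quinone methide. The upper ring A carries the C6 ketone para to O2, which leaves no C6–H for o-quinone → quinone-methide tautomerism and polarises the O3=C3–C2=O2 diene.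
3. 6-Oxopristimerol comes from C6–H oxidation (benzylic and allylic) of pristimerol diacetate, which comes from reduction/acetylation of pristimerin.
4. Ring order: the ten carbocycles arrive intact in the two monomers; the dioxane is the only ring made and the last one closed.

Key step: step 4

Assumption: pristimerin and tingenone, both catalogue natural products, are taken as the commercial starting materials, so the route is a convergent synthesis from the two monomers. Biogenetic friedelane numbering is used, with primed atoms for the tingenone-derived half.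

**Step 1**
Reactants: 1 pristimerin
Product: 3 pristimerol diacetate, via pristimerol 2 (not isolated)
Conditions: NaBH4, MeOH/THF, 0 °C, Ar; evaporate; Ac2O, pyridine, DMAP (cat.), rt
Reagents that add atoms: acetic anhydride, CC(=O)OC(C)=O
Why: 1,6-Hydride addition at C6 of the quinone methide aromatises ring A to the catechol, which is acetylated at once before air can re-oxidise it; no stereocenter is formed or touched.

**Step 2**
Reactants: 3 pristimerol diacetate
Product: 4 6-oxopristimerol diacetate
Conditions: CrO3, 3,5-dimethylpyrazole, CH2Cl2, −20 °C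
Reagents that add atoms: chromium trioxide, O=[Cr](=O)=O
Why: Chromium(VI) allylic/benzylic C–H oxidation: C6 is the only methylene that is both benzylic to ring A and allylic to C7=C8 (the other allylic positions, C9 and C14, are quaternary), so it should be taken selectively to the aryl enone while the acetates protect the catechol; no stereocenter is involved.

**Step 3**
Reactants: 4 6-oxopristimerol diacetate
Product: 5 6-oxopristimerol
Conditions: HCl (1.25 M in MeOH), CH2Cl2, rt, Ar
Reagents that add atoms: none
Why: Acid-catalysed transesterification of the two aryl acetates to methanol; the hindered C29 methyl ester can only exchange degenerately in MeOH, and the acidic medium keeps the free catechol from autoxidising.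

**Step 4**
Reactants: 5 6-oxopristimerol; 6 tingenone
Product: 8 target dimer CNP0228258.1, via o-quinone 7 (not isolated)
Conditions: 5, Ag2O, 4 Å MS, CH2Cl2, −20 °C, dark; filter (Celite, Ar) into 6 (1.5 equiv), CH2Cl2, −40 → 0 °C
Reagents that add atoms: none
Why: Ag2O dehydrogenates catechol 5 to o-quinone 7, whose O3=C3–C2=O2 unit is an electron-poor 4π heterodiene that adds across the electron-rich enol bond C3'(OH)=C4'(CH3) of 6 in an inverse-electron-demand hetero-Diels–Alder reaction, ring A of the upper half re-aromatising as the two C–O bonds form. The closest known reaction type is the [4+2] cycloaddition of o-quinones with enols, enol ethers and quinone-methide enols to give 2,3-dihydro-1,4-benzodioxines. The dioxane is closed by this intermolecular suprafacial [4+2], with O3–C4' leading and O2–C3' following (a 6-exo-trig hemiketalisation of the O2 phenoxide onto the C3' oxocarbenium if the process is stepwise). C4' and C3' should therefore form cis, and their absolute sense is set by attack on the α face of the flat A'/B' trienone, anti to the axial 9'β-methyl (C25') and 14'β-methyl that screen the β face; the C3' hemiketal can also correct itself by ring–chain tautomerism, so only the C4' face is decided kinetically. The step needs role, regio- and facial selectivity: the C6 ketone leaves 7 no C6–H to tautomerise to a quinone methide, so 7 can only be the diene and 6 only the dienophile, and the same ketone, para to O2, makes O3 the electrophilic terminus (attack there gives the O2 phenoxide conjugated with C6=O), which pairs with C4', the nucleophilic β-carbon of the enol. The carbodiene mode of 7 is disfavoured because it would join fully substituted carbons.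

**Compound list**

1 | pristimerin, methyl 3-hydroxy-2-oxo-24-nor-D:A-friedooleana-1(10),3,5,7-tetraen-29-oate (9β-, 14β-, 17β-, 20β-methyl, 13α-methyl, 18β-H, 20α-CO2Me) | COC(=O)[C@]1(C)CC[C@]2(C)CC[C@]3(C)C4=CC=C5C(C)=C(O)C(=O)C=C5[C@]4(C)CC[C@@]3(C)[C@@H]2C1 | starting material
2 | pristimerol, methyl 2,3-dihydroxy-24-nor-D:A-friedooleana-1,3,5(10),7-tetraen-29-oate (ring A catechol, C6H2, stereocenters as in 1) | COC(=O)[C@]1(C)CC[C@]2(C)CC[C@]3(C)C4=CCc5c(C)c(O)c(O)cc5[C@]4(C)CC[C@@]3(C)[C@@H]2C1 | intermediate
3 | pristimerol diacetate, the 2,3-di-O-acetate of 2 | COC(=O)[C@]1(C)CC[C@]2(C)CC[C@]3(C)C4=CCc5c(C)c(OC(C)=O)c(OC(C)=O)cc5[C@]4(C)CC[C@@]3(C)[C@@H]2C1 | intermediate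
4 | 6-oxopristimerol diacetate, 3 with C6 as ketone conjugated to ring A and C7=C8 | COC(=O)[C@]1(C)CC[C@]2(C)CC[C@]3(C)C4=CC(=O)c5c(C)c(OC(C)=O)c(OC(C)=O)cc5[C@]4(C)CC[C@@]3(C)[C@@H]2C1 | intermediate
5 | 6-oxopristimerol, methyl 2,3-dihydroxy-6-oxo-24-nor-D:A-friedooleana-1,3,5(10),7-tetraen-29-oate | COC(=O)[C@]1(C)CC[C@]2(C)CC[C@]3(C)C4=CC(=O)c5c(C)c(O)c(O)cc5[C@]4(C)CC[C@@]3(C)[C@@H]2C1 | intermediate
6 | tingenone, 3-hydroxy-24,29-dinor-D:A-friedooleana-1(10),3,5,7-tetraene-2,21-dione (9β-, 14β-, 17β-, 20β-methyl, 13α-methyl, 18β-H, 20α-H) | CC1=C(O)C(=O)C=C2C1=CC=C1[C@@]2(C)CC[C@@]2(C)[C@@H]3C[C@@H](C)C(=O)C[C@]3(C)CC[C@]12C | starting material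
7 | o-quinone of 5, methyl 2,3,6-trioxo-24-nor-D:A-friedooleana-1(10),4,7-trien-29-oate | COC(=O)[C@]1(C)CC[C@]2(C)CC[C@]3(C)C4=CC(=O)C5=C(C)C(=O)C(=O)C=C5[C@]4(C)CC[C@@]3(C)[C@@H]2C1 | intermediate
8 | CNP0228258.1, 6-oxopristimerol–tingenone dimer with cis-fused dioxane: O3–C4' and O2–C3' both α, 3'β-OH, 4'β-methyl, 2'-oxo, Δ1'(10'),5',7' | COC(=O)[C@]1(C)CC[C@]2(C)CC[C@]3(C)C4=CC(=O)c5c(cc6c(c5C)O[C@@]5(C)C7=CC=C8[C@@](C)(CC[C@@]9(C)[C@@H]%10C[C@@H](C)C(=O)C[C@]%10(C)CC[C@]89C)C7=CC(=O)[C@@]5(O)O6)[C@]4(C)CC[C@@]3(C)[C@@H]2C1 | target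

**Step count and risks**

Total step count: 4. Longest linear sequence: 4 steps (1 → 3 → 4 → 5 → 8); tingenone 6 enters unmodified in step 4.

Steps most likely to fail:

1. Step 4. The main risk is poor facial discrimination at the C3'=C4' bond, because the controlling 9'β-methyl is three bonds away. Reversed regiochemistry and self-condensation of the o-quinone are further risks. The fallback replaces substrate control by catalyst control in a stepwise ionic [4+2]. It sets out from 6, which is silylated (TBSOTf, 2,6-lutidine, CH2Cl2, −78 °C) to tingenone 3-O-tert-butyldimethylsilyl enol ether F1. o-Quinone 7, generated from 5 as in step 4, is bound through its 1,2-dicarbonyl unit to a chiral copper(II) bis(oxazoline) Lewis acid (both ligand enantiomers are tried to find the matched pair) and combined with F1 at −78 °C. This Lewis-acid-mediated addition/ring closure of a silyl enol ether to an o-quinone should give the 3'-O-tert-butyldimethylsilyl ketal of the target F2. HF·pyridine (THF, 0 °C) then frees the hemiketal, and the route comes back at 8.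

2. Step 2. The risk is over-oxidation or unselective oxidation by chromium(VI), with attack on the aryl methyl C23 or on the C7=C8 bond. The fallback is a two-stage halogenation/oxidation that sets out from 3. Radical bromination (NBS, AIBN, PhCF3, 80 °C) at the doubly activated C6 should give 6-bromopristimerol diacetate F3 as C6 epimers. Kornblum oxidation (DMSO, NaHCO3, 60 °C) should then convert the bromide into the ketone, and the route comes back at 4.

3. Step 3. The risk is sluggish cleavage of the hindered 3-acetate, or autoxidation of the liberated catechol on prolonged reaction. The fallback changes the protecting group and sets out from 1. NaBH4 reduction to 2 as in step 1 is followed by TBSCl, imidazole, DMF, which should give pristimerol bis(tert-butyldimethylsilyl) ether F4. The CrO3/3,5-dimethylpyrazole oxidation of step 2 then gives 6-oxopristimerol bis(tert-butyldimethylsilyl) ether F5. TBAF buffered with AcOH (THF, 0 °C) removes both silyl groups under non-basic conditions, and the route comes back at 5.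

**Further compounds**

F1 | step 4 | tingenone 3-O-tert-butyldimethylsilyl enol ether | CC1=C(O[Si](C)(C)C(C)(C)C)C(=O)C=C2C1=CC=C1[C@@]2(C)CC[C@@]2(C)[C@@H]3C[C@@H](C)C(=O)C[C@]3(C)CC[C@]12C
F2 | step 4 | 3'-O-tert-butyldimethylsilyl ketal of target 8 | COC(=O)[C@]1(C)CC[C@]2(C)CC[C@]3(C)C4=CC(=O)c5c(cc6c(c5C)O[C@@]5(C)C7=CC=C8[C@@](C)(CC[C@@]9(C)[C@@H]%10C[C@@H](C)C(=O)C[C@]%10(C)CC[C@]89C)C7=CC(=O)[C@@]5(O[Si](C)(C)C(C)(C)C)O6)[C@]4(C)CC[C@@]3(C)[C@@H]2C1
F3 | step 2 | 6-bromopristimerol diacetate (C6 epimers) | COC(=O)[C@]1(C)CC[C@]2(C)CC[C@]3(C)C4=CC(Br)c5c(C)c(OC(C)=O)c(OC(C)=O)cc5[C@]4(C)CC[C@@]3(C)[C@@H]2C1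
F4 | step 3 | pristimerol bis(tert-butyldimethylsilyl) ether | COC(=O)[C@]1(C)CC[C@]2(C)CC[C@]3(C)C4=CCc5c(C)c(O[Si](C)(C)C(C)(C)C)c(O[Si](C)(C)C(C)(C)C)cc5[C@]4(C)CC[C@@]3(C)[C@@H]2C1
F5 | step 3 | 6-oxopristimerol bis(tert-butyldimethylsilyl) ether | COC(=O)[C@]1(C)CC[C@]2(C)CC[C@]3(C)C4=CC(=O)c5c(C)c(O[Si](C)(C)C(C)(C)C)c(O[Si](C)(C)C(C)(C)C)cc5[C@]4(C)CC[C@@]3(C)[C@@H]2C1
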